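**Plan**
Numbering: ring C1 (CHOH), C2=C3, C4H2, C5 (quaternary carbinol), C6H2. The side chain is C1′–C16′, with the Z-alkene at C12′=C13′ and phenyl on C16′.
Cuts: the C1–OH/C2=C3 allylic alcohol is traced back to a C1=C2 alkene. Then C1′–C2′ is cut (spiro-epoxide plus C15 organocopper), then C11′–C12′ (acetylide alkylation), and last C3–C4 and C5–C6 ([4+2]).
Enabling feature: C5 carries O and C1′ and lies between the two ring CH2 groups C4 and C6 of a six-membered carbocycle. It therefore maps onto the α-carbon of a 2-acyloxyacrolein (C4=C5, CHO = C1′), and C6–C1=C2–C3 maps onto butadiene.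
Forward order: the only ring closes first. CHO/OBz then become the spiro-epoxide, the chain is joined at C1′–C2′, and the ring alkene is transposed as the C1 oxygen is introduced.
Stereochemistry: C5 comes from catalyst-controlled face selection in the cycloaddition. C1 is relayed from C5 through a bridging carbonate (cis-1,3). The Z-alkene comes from Lindlar semihydrogenation.

Key step: step 3

Assumption: the acyloxyacrolein is taken to bind to the oxazaborolidinium ion as 2-bromoacrolein does, which points to the (R)-prolinol-derived catalyst for the S adduct; if the sense proved opposite, the equally available (S)-catalyst would be used and nothing else would change.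

Step 1
Reactants: 1 2,2-dimethyl-1,3-dioxan-5-one
Product: 3 2,2-dimethyl-4H-1,3-dioxin-5-yl benzoate, via potassium enolate 2 (not isolated)
Conditions: KHMDS, THF, −78 °C; BzCl, −78 → 0 °C
Reagents that add atoms: benzoyl chloride, O=C(Cl)c1ccccc1
Why: O-acylation of a ketone enolate, in which the loosely paired potassium enolate meets the hard acyl chloride at oxygen rather than carbon to give the enol ester, while the low temperature holds back self-aldol addition of the dioxanone.

Step 2
Reactants: 3 2,2-dimethyl-4H-1,3-dioxin-5-yl benzoate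
Product: 4 2-(benzoyloxy)acrolein (1-formylvinyl benzoate)
Conditions: toluene, 110 °C, N2 sweep, BHT (cat.)
Reagents that add atoms: none
Why: Retro-hetero-Diels–Alder reaction, since the 4H-1,3-dioxin is the formal cycloadduct of an enal and acetone, so heating breaks O1–C2 and O3–C4 and escape of the volatile ketone drives the equilibrium to the enal.

Step 3
Reactants: 4 2-(benzoyloxy)acrolein; 5 buta-1,3-diene
Product: 6 (S)-1-formylcyclohex-3-en-1-yl benzoate
Conditions: B-(o-tolyl)oxazaborolidine from (R)-α,α-diphenylprolinol, protonated with Tf2NH (15 mol %), 5 (10 equiv, condensed), CH2Cl2, −78 → −40 °C, closed vessel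
Reagents that add atoms: none
Why: The formyl oxygen of 4 binds to the cationic boron centre, which lowers the enal LUMO far enough for the unactivated diene, and a concerted but asynchronous suprafacial [4π+2π] cycloaddition then forms C3–C4 and C5–C6 in one event. The closest known reaction type is the enantioselective Diels–Alder reaction of α-substituted acroleins (2-bromo-, 2-methyl- and 2-acyloxyacroleins) with simple acyclic dienes under chiral cationic boron Lewis acids or chiral ammonium salts. The cyclohexene ring C1–C6 closes in the intermolecular [4+2] mode, with all six ring atoms supplied by the two partners and the new alkene at C1=C2. The only new stereocentre, C5, is set by the catalyst: B–O coordination and a formyl C–H···O contact hold the s-trans enal above one aryl group of the diarylcarbinol unit, which screens the Re face of C5, so the diene should add to the Si face (O > CHO > CH2) and give the S configuration. Face selection is the only selectivity needed, because with the C2v-symmetric, unsubstituted diene both orientations and both endo/exo modes lead to the same product, and the very different geminal groups on the sp2 carbon (OBz against CHO) give the catalyst a handle that the two nearly identical CH2 arms of the product could not offer. Excess diene and low temperature are meant to let cycloaddition outrun polymerisation of the dienophile.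

Step 4
Reactants: 6 (S)-1-formylcyclohex-3-en-1-yl benzoate
Product: 7 (S)-1-(hydroxymethyl)cyclohex-3-en-1-ol
Conditions: LiAlH4, Et2O, 0 °C → rt; aqueous quench
Reagents that add atoms: none
Why: Hydride reduction turns the formyl group into C1′H2OH and cleaves the benzoate at its acyl carbon in the same operation, so the C5–O bond and the configuration stay untouched and acyl migration is of no concern.

Step 5
Reactants: 7 (S)-1-(hydroxymethyl)cyclohex-3-en-1-ol
Product: 9 (3S)-1-oxaspiro[2.5]oct-5-ene, via primary tosylate 8 (not isolated)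
Conditions: NaH (2.2 equiv), THF, 0 °C; N-tosylimidazole, 0 °C → rt; pentane extraction, careful concentration (volatile)
Reagents that add atoms: none
Why: One-pot sulfonylation and intramolecular Williamson closure (3-exo-tet), in which the unhindered primary alkoxide takes the tosyl group and the tertiary alkoxide then displaces it at C1′, so C5 keeps its oxygen and its configuration.

Step 6
Reactants: 10 5-phenylpent-1-yne; 11 1,10-dibromodecane
Product: 13 (15-bromopentadec-4-yn-1-yl)benzene, via lithium acetylide 12 (not isolated)
Conditions: n-BuLi, THF, −78 → 0 °C; 11 (3 equiv), DMPU, 0 °C → rt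
Reagents that add atoms: none
Why: SN2 alkylation of a lithium acetylide with a primary bromide in a dipolar cosolvent, where a threefold excess of the cheap symmetrical dibromide suppresses double alkylation and the surplus is removed by distillation.

Step 7
Reactants: 13 (15-bromopentadec-4-yn-1-yl)benzene
Product: 14 [(Z)-15-bromopentadec-4-en-1-yl]benzene
Conditions: H2 (1 atm), Lindlar catalyst, quinoline, hexane, rt
Reagents that add atoms: none
Why: Lindlar semihydrogenation delivers H2 syn to the adsorbed alkyne on poisoned palladium, which sets the Z geometry of the future C12′=C13′ and leaves the primary bromide and the arene alone.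

Step 8
Reactants: 14 [(Z)-15-bromopentadec-4-en-1-yl]benzene; 9 (3S)-1-oxaspiro[2.5]oct-5-ene
Product: 16 (S)-1-[(Z)-16-phenylhexadec-12-en-1-yl]cyclohex-3-en-1-ol, via Grignard reagent 15 (not isolated)
Conditions: Mg, THF, 40 °C; CuI (10 mol %), then 9, THF, −30 → 0 °C
Reagents that add atoms: none
Why: Copper-catalysed Grignard opening of a 2,2-disubstituted epoxide, in which the organocopper species attacks the unhindered CH2 terminus (C1′) in SN2 fashion, forms C1′–C2′ and frees the tertiary alkoxide without touching the C5–O bond.

Step 9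
Reactants: 16 (S)-1-[(Z)-16-phenylhexadec-12-en-1-yl]cyclohex-3-en-1-ol
Product: 18 tert-butyl (S)-1-[(Z)-16-phenylhexadec-12-en-1-yl]cyclohex-3-en-1-yl carbonate, via lithium alkoxide 17 (not isolated)
Conditions: n-BuLi, THF, −78 → 0 °C; Boc2O, 0 °C → rt
Reagents that add atoms: di-tert-butyl dicarbonate, CC(C)(C)OC(=O)OC(=O)OC(C)(C)C
Why: Acylation of a preformed tertiary lithium alkoxide with Boc2O is the standard route to carbonates of hindered alcohols that respond poorly to amine catalysis.

Step 10
Reactants: 18 tert-butyl (S)-1-[(Z)-16-phenylhexadec-12-en-1-yl]cyclohex-3-en-1-yl carbonate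
Product: 19 (1S,5S,6S)-6-iodo-1-[(Z)-16-phenylhexadec-12-en-1-yl]-2,4-dioxabicyclo[3.3.1]nonan-3-one (carbonate bridging the C1 and C5 oxygens on one ring face, iodine on C2 on the opposite face)
Conditions: NIS (1.1 equiv), CH2Cl2/MeCN, −20 → 0 °C, dark
Reagents that add atoms: N-iodosuccinimide, O=C1CCC(=O)N1I
Why: Iodocarbonate cyclisation of a homoallylic tert-butyl carbonate, in which iodonium formation is reversible on both alkenes but only the ring alkene has the axial carbonate carbonyl within reach, so anti opening at C1 (six-membered carbonate rather than seven-membered at C2) places the new C1–O bond cis to C5–O and the iodine trans on C2, and loss of isobutene makes the capture irreversible.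

Step 11
Reactants: 19 (1S,5S,6S)-6-iodo-1-[(Z)-16-phenylhexadec-12-en-1-yl]-2,4-dioxabicyclo[3.3.1]nonan-3-one
Product: 20 (1S,5S)-1-[(Z)-16-phenylhexadec-12-en-1-yl]-2,4-dioxabicyclo[3.3.1]non-6-en-3-one
Conditions: DBU, toluene, 80 °C
Reagents that add atoms: none
Why: E2 dehydroiodination, since in the rigid bicycle the axial C2–I bond is antiperiplanar only to the axial hydrogen on C3 (the hydrogen on C1 is equatorial), so the C2=C3 alkene should form with the carbonate and both stereocentres intact.

Step 12
Reactants: 20 (1S,5S)-1-[(Z)-16-phenylhexadec-12-en-1-yl]-2,4-dioxabicyclo[3.3.1]non-6-en-3-one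
Product: 21 (1S,3S)-1-[(Z)-16-phenylhexadec-12-en-1-yl]cyclohex-4-ene-1,3-diol (cis-diol, target)
Conditions: NaOH (aq), THF/MeOH, rt
Reagents that add atoms: none
Why: Saponification of the cyclic carbonate by attack at the carbonyl carbon (acyl–oxygen cleavage) releases both hydroxyl groups with retention at C1 and C5 and affects neither alkene.

**Compound list**
1 | 2,2-dimethyl-1,3-dioxan-5-one | CC1(C)OCC(=O)CO1 | starting material
2 | potassium 2,2-dimethyl-4H-1,3-dioxin-5-olate | CC1(C)OCC([O-])=CO1.[K+] | intermediate
3 | 2,2-dimethyl-4H-1,3-dioxin-5-yl benzoate | CC1(C)OCC(OC(=O)c2ccccc2)=CO1 | intermediate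
4 | 2-(benzoyloxy)acrolein | C=C(C=O)OC(=O)c1ccccc1 | intermediate
5 | buta-1,3-diene | C=CC=C | starting material
6 | (S)-1-formylcyclohex-3-en-1-yl benzoate | C1=CCC[C@@](OC(=O)c2ccccc2)(C=O)C1 | intermediate
7 | (S)-1-(hydroxymethyl)cyclohex-3-en-1-ol | C1=CCC[C@@](O)(CO)C1 | intermediate
8 | [(S)-1-hydroxycyclohex-3-en-1-yl]methyl 4-methylbenzenesulfonate | C1=CCC[C@@](O)(COS(=O)(=O)c2ccc(C)cc2)C1 | intermediate
9 | (3S)-1-oxaspiro[2.5]oct-5-ene | C1=CCC[C@@]2(CO2)C1 | intermediate
10 | 5-phenylpent-1-yne | C#CCCCc1ccccc1 | starting material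
11 | 1,10-dibromodecane | BrCCCCCCCCCCBr | starting material
12 | lithium 5-phenylpent-1-yn-1-ide | [Li]C#CCCCc1ccccc1 | intermediate
13 | (15-bromopentadec-4-yn-1-yl)benzene | BrCCCCCCCCCCC#CCCCc1ccccc1 | intermediate
14 | [(Z)-15-bromopentadec-4-en-1-yl]benzene | BrCCCCCCCCCC/C=C\CCCc1ccccc1 | intermediate
15 | [(Z)-15-phenylpentadec-11-en-1-yl]magnesium bromide | Br[Mg]CCCCCCCCCC/C=C\CCCc1ccccc1 | intermediate
16 | (S)-1-[(Z)-16-phenylhexadec-12-en-1-yl]cyclohex-3-en-1-ol | C1=CCC[C@@](O)(CCCCCCCCCCC/C=C\CCCc2ccccc2)C1 | intermediate
17 | lithium (S)-1-[(Z)-16-phenylhexadec-12-en-1-yl]cyclohex-3-en-1-olate | C1=CCC[C@@]([O-])(CCCCCCCCCCC/C=C\CCCc2ccccc2)C1.[Li+] | intermediate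
18 | tert-butyl (S)-1-[(Z)-16-phenylhexadec-12-en-1-yl]cyclohex-3-en-1-yl carbonate | C1=CCC[C@@](OC(=O)OC(C)(C)C)(CCCCCCCCCCC/C=C\CCCc2ccccc2)C1 | intermediate
19 | (1S,5S,6S)-6-iodo-1-[(Z)-16-phenylhexadec-12-en-1-yl]-2,4-dioxabicyclo[3.3.1]nonan-3-one | O=C1O[C@H]2C[C@](CCCCCCCCCCC/C=C\CCCc3ccccc3)(CC[C@@H]2I)O1 | intermediate
20 | (1S,5S)-1-[(Z)-16-phenylhexadec-12-en-1-yl]-2,4-dioxabicyclo[3.3.1]non-6-en-3-one | O=C1O[C@H]2C[C@](CCCCCCCCCCC/C=C\CCCc3ccccc3)(CC=C2)O1 | intermediate
21 | (1S,3S)-1-[(Z)-16-phenylhexadec-12-en-1-yl]cyclohex-4-ene-1,3-diol | O[C@@H]1C=CC[C@@](O)(CCCCCCCCCCC/C=C\CCCc2ccccc2)C1 | target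

**Totals**
Total step count: 12.
Longest linear sequence: 10 steps (steps 1–5 and 8–12, from 1 to 21).

**Steps most likely to fail**

Step 3. The unactivated diene may react too slowly, so that acid-induced polymerisation of the dienophile takes over. Face discrimination may also erode if the benzoate carbonyl competes with the formyl group for boron. The fallback sets out from 4 and 5 and comes back at 7. It keeps the same cycloaddition but replaces catalyst control by classical resolution.
- The two partners are heated without catalyst (toluene, 110 °C, sealed tube, BHT) to give racemic 1-formylcyclohex-3-en-1-yl benzoate F1.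
- Pinnick oxidation (NaClO2, NaH2PO4, 2-methylbut-2-ene) gives racemic 1-(benzoyloxy)cyclohex-3-ene-1-carboxylic acid F2.
- Fractional crystallisation with 1-phenylethylamine, whichever enantiomer gives the less soluble salt with the required acid, should furnish the 1-phenylethylammonium salt of the (S)-acid F3.
- Dilute HCl releases (S)-1-(benzoyloxy)cyclohex-3-ene-1-carboxylic acid F4.
- LiAlH4 reduces the carboxyl group and cleaves the benzoate to give 7.

Step 10. Electrophilic iodine may engage the chain alkene (addition or Z-to-E isomerisation). The hindered tertiary carbonate may also be slow to reach the diaxial geometry needed for closure. The fallback sets out from 16 and comes back at 21. It avoids electrophilic halogen altogether.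
- Hydroxyl-directed epoxidation (VO(acac)2, t-BuOOH, CH2Cl2) should act only on the alkene within reach of the vanadium-bound C5 alkoxide. It gives (1S,3S,6R)-3-[(Z)-16-phenylhexadec-12-en-1-yl]-7-oxabicyclo[4.1.0]heptan-3-ol F7, the epoxide cis to the hydroxyl group.
- In the half-chair with the chain equatorial and the hydroxyl group axial, sodium phenylselenide (PhSeSePh, NaBH4, EtOH) should open the epoxide trans-diaxially at C2. The product is (1S,3S,4S)-1-[(Z)-16-phenylhexadec-12-en-1-yl]-4-(phenylselanyl)cyclohexane-1,3-diol F8.
- Oxidation (H2O2, pyridine, THF, 0 °C → rt) gives the corresponding selenoxide F9. Its syn-elimination runs away from the carbinol carbon and delivers 21.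

Step 8. Magnesium halide may induce rearrangement of the 2,2-disubstituted epoxide or halohydrin formation before the C–C bond forms, and the volatile epoxide may be lost on handling. The fallback sets out from 14 and 9 and comes back at 16. It uses a stabilised carbanion in place of the organocopper reagent.
- Sodium benzenesulfinate (DMF, 60 °C) converts 14 into [(Z)-15-phenylpentadec-11-en-1-yl] phenyl sulfone F5.
- F5 is deprotonated with n-BuLi (THF/DMPU, −78 °C) and warmed with 9. This gives (1S)-1-[(Z)-16-phenyl-2-(phenylsulfonyl)hexadec-12-en-1-yl]cyclohex-3-en-1-ol F6, whose mixture at C2′ is of no consequence.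
- Reductive desulfonylation (Na/Hg, Na2HPO4, MeOH) gives 16.

**Further compounds**
F1 | step 3 | racemic 1-formylcyclohex-3-en-1-yl benzoate | O=CC1(OC(=O)c2ccccc2)CC=CCC1
F2 | step 3 | racemic 1-(benzoyloxy)cyclohex-3-ene-1-carboxylic acid | OC(=O)C1(OC(=O)c2ccccc2)CC=CCC1
F3 | step 3 | 1-phenylethylammonium (S)-1-(benzoyloxy)cyclohex-3-ene-1-carboxylate (the cation, a single enantiomer, is drawn without its configuration) | C1=CCC[C@@](OC(=O)c2ccccc2)(C(=O)[O-])C1.CC([NH3+])c1ccccc1
F4 | step 3 | (S)-1-(benzoyloxy)cyclohex-3-ene-1-carboxylic acid | C1=CCC[C@@](OC(=O)c2ccccc2)(C(=O)O)C1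
F5 | step 8 | [(Z)-15-phenylpentadec-11-en-1-yl] phenyl sulfone | O=S(=O)(CCCCCCCCCC/C=C\CCCc1ccccc1)c1ccccc1
F6 | step 8 | (1S)-1-[(Z)-16-phenyl-2-(phenylsulfonyl)hexadec-12-en-1-yl]cyclohex-3-en-1-ol | C1=CCC[C@@](O)(CC(CCCCCCCCC/C=C\CCCc2ccccc2)S(=O)(=O)c2ccccc2)C1
F7 | step 10 | (1S,3S,6R)-3-[(Z)-16-phenylhexadec-12-en-1-yl]-7-oxabicyclo[4.1.0]heptan-3-ol | O[C@@]1(CCCCCCCCCCC/C=C\CCCc3ccccc3)CC[C@H]2O[C@H]2C1
F8 | step 10 | (1S,3S,4S)-1-[(Z)-16-phenylhexadec-12-en-1-yl]-4-(phenylselanyl)cyclohexane-1,3-diol | O[C@@H]1[C@@H]([Se]c2ccccc2)CC[C@@](O)(CCCCCCCCCCC/C=C\CCCc2ccccc2)C1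
F9 | step 10 | (1S,3S,4S)-1-[(Z)-16-phenylhexadec-12-en-1-yl]-4-(phenylseleninyl)cyclohexane-1,3-diol | O[C@@H]1[C@@H]([Se](=O)c2ccccc2)CC[C@@](O)(CCCCCCCCCCC/C=C\CCCc2ccccc2)C1
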